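Lupalbigenin is genistein carrying 3-methylbut-2-enyl groups at C6 (ring A) and C3' (ring B), each ortho to a phenolic oxygen (O5 and O4'). Both C–C bonds are therefore traced back to O–C bonds: a 7-O-silylated genistein whose O5 and O4' bear 2-methylbut-3-en-2-yl groups. On heating with Eu(fod)3, two aromatic Claisen [3,3] shifts move both allyl units from oxygen to carbon with allylic inversion, giving the normal prenyl groups and freeing both phenols in one operation. The step exploits the fact that C6 is the only free ortho carbon of O5 (C4a is a ring-fusion carbon) and that C3' and C5' of ring B are equivalent.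

Key step: step 4

Remark on the chemistry: 3-chloro-3-methylbut-1-yne is taken as a purchased reagent, and in the key step the ring A ether is assumed to rearrange before the ring B ether (the reverse order would lead to the same product).

Step 1
Reactants: 1 genistein; 2 chlorotriisopropylsilane
Product: 3 7-O-triisopropylsilylgenistein
Conditions: t-BuOK (1.0 equiv), DMF, 0 °C; then TIPSCl (1.0 equiv), 0 °C → rt
Reagents that add atoms: chlorotriisopropylsilane, CC(C)[Si](Cl)(C(C)C)C(C)C
Why: Regioselective O-silylation of a phenoxide: the 7-hydroxyl, para to the C4 carbonyl and thus a vinylogous carboxylic acid, is markedly more acidic than the 4'-hydroxyl, so one equivalent of base should form only the 7-phenoxide, which takes up the bulky silyl chloride while the hydrogen-bonded 5-hydroxyl stays untouched.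

Step 2
Reactants: 3 7-O-triisopropylsilylgenistein; 4 3-chloro-3-methylbut-1-yne
Product: 6 7-O-triisopropylsilyl-5,4'-bis-O-(2-methylbut-3-yn-2-yl)genistein, via 4'-O-propargyl monoether 5 (not isolated)
Conditions: 4 (5 equiv, in portions), DBU (5 equiv), CuCl2 (5 mol%), MeCN, 0 °C → rt, Ar
Reagents that add atoms: 3-chloro-3-methylbut-1-yne, C#CC(C)(C)Cl
Why: Copper-catalysed propargylic etherification, in which a copper acetylide of 4 loses chloride to a copper allenylidene that the phenoxides capture at the tertiary carbon (a bond out of reach of SN2 alkylation); the free 4'-hydroxyl should react first (5) and the hydrogen-bonded 5-hydroxyl afterwards under excess reagent, while the hindered aryl silyl ether should tolerate anhydrous DBU at or below room temperature.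

Step 3
Reactants: 6 7-O-triisopropylsilyl-5,4'-bis-O-(2-methylbut-3-yn-2-yl)genistein
Product: 7 7-O-triisopropylsilyl-5,4'-bis-O-(2-methylbut-3-en-2-yl)genistein
Conditions: H2 (1 atm), Pd/CaCO3 poisoned with Pb(OAc)2, quinoline, EtOAc, rt, stopped after uptake of 2 equiv H2
Reagents that add atoms: none
Why: Lindlar-type semihydrogenation: the poisoned palladium surface binds terminal alkynes far more strongly than the vinyl groups formed or the aryl-conjugated C2=C3 bond of the pyranone, so reduction should stop at the two vinyl groups, and room temperature keeps the new tertiary allyl ethers from rearranging early.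

Step 4
Reactants: 7 7-O-triisopropylsilyl-5,4'-bis-O-(2-methylbut-3-en-2-yl)genistein
Product: 11 7-O-triisopropylsilyllupalbigenin, via ring A C6-dienone 8 (not isolated), via 6-prenyl 4'-ether 9 (not isolated), via ring B C3'-dienone 10 (not isolated)
Conditions: Eu(fod)3 (10 mol%), NaHCO3, PhMe, 60 → 110 °C, Ar
Reagents that add atoms: none
Why: Each aryl 2-methylbut-3-en-2-yl ether should undergo a concerted suprafacial [3,3] shift through a chair-like six-membered transition state in which the terminal vinyl CH2 bonds to the ortho ring carbon while the O–C(CH3)2 bond breaks, so the allyl unit arrives inverted as a normal 3-methylbut-2-enyl group, and the cyclohexadienones 8 and 10 then tautomerise to the phenols. The reaction type is the aromatic Claisen rearrangement of aryl 1,1-dimethylallyl ethers, assisted here by Eu(fod)3, whose trivalent europium binds the C4 carbonyl and O5 and polarises the ring A ether, so that ring A is expected to react first (giving 9) and ring B on further heating. No ring is closed and no stereocentre is formed, since the transient sp3 centres at C6 and C3' are erased on enolisation. Site selectivity is fixed by the substrate: O5 has only C6 as a free ortho carbon because C4a is a ring-fusion carbon, and O4' has two equivalent ortho carbons, C3' and C5'. The gem-dimethyl groups weaken the O–C bond, so both shifts should run at or below about 110 °C, under conditions that the silyl ether and the pyranone should tolerate. The one competing path, a Cope shift of the C6 prenyl group of dienone 8 on to C8, would have to build a congested C8–C(CH3)2 bond and should lose to fast enolisation to the hydrogen-bonded 5-hydroxyl, while NaHCO3 keeps the medium free of acid so that the new ortho-prenylphenols do not close to chromans.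

Step 5
Reactants: 11 7-O-triisopropylsilyllupalbigenin
Product: 12 lupalbigenin
Conditions: Bu4NF (1.1 equiv), AcOH (1.1 equiv), THF, 0 °C
Reagents that add atoms: none
Why: Fluoride-induced cleavage of an aryl silyl ether, driven by the strong Si–F bond and eased by the good leaving ability of the 7-phenoxide; buffering with acetic acid keeps the medium near neutral, so neither acid-promoted closure of the ortho-prenylphenols to chromans nor base damage to the pyranone is expected.

Compound list
1 | genistein (5,7,4'-trihydroxyisoflavone) | O=c1c(-c2ccc(O)cc2)coc2cc(O)cc(O)c12 | starting material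
2 | chlorotriisopropylsilane | CC(C)[Si](Cl)(C(C)C)C(C)C | starting material
3 | 7-O-triisopropylsilylgenistein (5,4'-dihydroxy-7-triisopropylsilyloxyisoflavone) | CC(C)[Si](Oc1cc(O)c2c(=O)c(-c3ccc(O)cc3)coc2c1)(C(C)C)C(C)C | intermediate
4 | 3-chloro-3-methylbut-1-yne | C#CC(C)(C)Cl | starting material
5 | 7-O-triisopropylsilyl-4'-O-(2-methylbut-3-yn-2-yl)genistein, 5-hydroxyl free (not isolated) | CC(C)[Si](Oc1cc(O)c2c(=O)c(-c3ccc(OC(C)(C)C#C)cc3)coc2c1)(C(C)C)C(C)C | intermediate
6 | 7-O-triisopropylsilyl-5,4'-bis-O-(2-methylbut-3-yn-2-yl)genistein | CC(C)[Si](Oc1cc(OC(C)(C)C#C)c2c(=O)c(-c3ccc(OC(C)(C)C#C)cc3)coc2c1)(C(C)C)C(C)C | intermediate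
7 | 7-O-triisopropylsilyl-5,4'-bis-O-(2-methylbut-3-en-2-yl)genistein | CC(C)[Si](Oc1cc2occ(-c3ccc(OC(C)(C)C=C)cc3)c(=O)c2c(OC(C)(C)C=C)c1)(C(C)C)C(C)C | intermediate
8 | 6-(3-methylbut-2-enyl)-3-[4-(2-methylbut-3-en-2-yloxy)phenyl]-7-triisopropylsilyloxy-6H-chromene-4,5-dione; ring A cyclohexa-2,4-dienone with sp3 C6, racemic at C6 (not isolated) | CC(C)=CCC1C(=O)C2=C(C=C1O[Si](C(C)C)(C(C)C)C(C)C)OC=C(c1ccc(OC(C)(C)C=C)cc1)C2=O | intermediate
9 | 7-O-triisopropylsilyl-6-(3-methylbut-2-enyl)-4'-O-(2-methylbut-3-en-2-yl)genistein, 5-hydroxyl free (not isolated) | CC(C)=CCc1c(O[Si](C(C)C)(C(C)C)C(C)C)cc2occ(-c3ccc(OC(C)(C)C=C)cc3)c(=O)c2c1O | intermediate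
10 | 5-hydroxy-6-(3-methylbut-2-enyl)-3-[3-(3-methylbut-2-enyl)-4-oxocyclohexa-1,5-dien-1-yl]-7-triisopropylsilyloxychromen-4-one; ring B cyclohexa-2,4-dienone with sp3 C3', racemic at C3' (not isolated) | CC(C)=CCc1c(O[Si](C(C)C)(C(C)C)C(C)C)cc2occ(C3=CC(CC=C(C)C)C(=O)C=C3)c(=O)c2c1O | intermediate
11 | 7-O-triisopropylsilyllupalbigenin (6,3'-bis(3-methylbut-2-enyl)-7-O-triisopropylsilylgenistein) | CC(C)=CCc1cc(-c2coc3cc(O[Si](C(C)C)(C(C)C)C(C)C)c(CC=C(C)C)c(O)c3c2=O)ccc1O | intermediate
12 | lupalbigenin (6,3'-bis(3-methylbut-2-enyl)genistein; no stereocentres) | CC(C)=CCc1cc(-c2coc3cc(O)c(CC=C(C)C)c(O)c3c2=O)ccc1O | target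

Total step count: 5. Longest linear sequence: 5 steps (1 → 3 → 6 → 7 → 11 → 12).

Steps most likely to fail

1. Step 4 (key step). What may go wrong: heterolysis of the tertiary O–C bonds under Lewis acid and heat instead of the concerted shift (loss of the C5 unit as isoprene, or recombination at the wrong carbon), acid-promoted closure of a freshly formed ortho-prenylphenol to a 2,2-dimethylchroman, or a following Cope shift from C6 to C8. Fallback (cross-coupling in place of sigmatropy), setting out from 3 and returning at 11: iodination of 3 with benzyltrimethylammonium dichloroiodate (2 equiv) and CaCO3 in CH2Cl2–MeOH at rt should place iodine ortho to each free hydroxyl, at C6 under the direction of the free 5-hydroxyl with O7 capped and at C3' on ring B, to give 6,3'-diiodo-7-O-triisopropylsilylgenistein F1. A twofold Stille coupling of F1 with tributyl(3-methylbut-2-enyl)stannane and Pd(PPh3)4 in DMF at 90 °C should then attach both prenyl groups through their primary carbons and give 11, which continues with step 5.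

2. Step 2. What may go wrong: stalling at the monoether because the hydrogen-bonded, peri-hindered 5-hydroxyl captures the copper-bound electrophile too slowly while the chloride is consumed by elimination, or base-induced loss of the silyl group followed by alkylation at O7. Fallback (allylic instead of propargylic substitution, which also makes step 3 unnecessary), setting out from 3 and returning at 7: 2-methylbut-3-en-2-ol is converted with n-BuLi and Boc2O in THF at −78 °C → rt into tert-butyl 2-methylbut-3-en-2-yl carbonate F2. Compound 3 is then treated with F2 (4 equiv) and Pd(PPh3)4 (5 mol%) in THF at 0 °C. Zerovalent palladium ionises the carbonate with loss of CO2, the tert-butoxide so formed deprotonates the phenols under otherwise neutral conditions, and the phenoxides attack the more substituted end of the 1,1-dimethylallyl palladium cation under kinetic control (Tsuji–Trost O-allylation). This should give 7 directly, provided the reaction is stopped before the ether re-ionises to the linear prenyl ether.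

3. Step 1. What may go wrong: poor discrimination between O7 and O4', leading to silylation at both oxygens or to silyl transfer on to the 4'-phenoxide. Fallback (selective unmasking instead of selective masking), setting out from 1 and returning at 3: peracetylation of 1 (Ac2O, pyridine, rt) gives genistein triacetate F3. The 7-O-acetyl group, the ester of the most acidic phenol, is removed selectively with PhSH and imidazole in NMP at 0 °C to give 5,4'-di-O-acetylgenistein F4. Silylation of its only free hydroxyl (TIPSCl, imidazole, DMF, rt) gives 5,4'-di-O-acetyl-7-O-triisopropylsilylgenistein F5. Ammonolysis of the two aryl acetates (NH3, MeOH–THF, 0 °C), which attacks the acyl carbons and should leave the hindered silyl ether alone, then gives 3.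

Further compounds
F1 | step 4 | 6,3'-diiodo-7-O-triisopropylsilylgenistein | CC(C)[Si](Oc1cc2occ(-c3ccc(O)c(I)c3)c(=O)c2c(O)c1I)(C(C)C)C(C)C
F2 | step 2 | tert-butyl 2-methylbut-3-en-2-yl carbonate | CC(C)(C)OC(=O)OC(C)(C)C=C
F3 | step 1 | genistein triacetate (5,7,4'-tri-O-acetylgenistein) | CC(=O)Oc1ccc(-c2coc3cc(OC(C)=O)cc(OC(C)=O)c3c2=O)cc1
F4 | step 1 | 5,4'-di-O-acetylgenistein | CC(=O)Oc1ccc(-c2coc3cc(O)cc(OC(C)=O)c3c2=O)cc1
F5 | step 1 | 5,4'-di-O-acetyl-7-O-triisopropylsilylgenistein | CC(=O)Oc1ccc(-c2coc3cc(O[Si](C(C)C)(C(C)C)C(C)C)cc(OC(C)=O)c3c2=O)cc1
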